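Slowness was what I saw first in the green flask: after 120 min, 17.9% of the D had gone, and L held 4.9% of the charge.

| setting | green | blue | flask |
|---|---|---|---|
| D | 0.20 M | 0.40 M | 0.20 M |
| Q | 0.20 M | 0.20 M | 0.200 M |
| X | 0.46 mM | 0.46 mM | 0.46 mM |
| remark | the very flask that is asked about, followed so far | run made earlier |  |
| time |  |  | 4.0 h |

green run (percent of the D charged)

| time / min | L / % | D / % |
|---|---|---|
| 10.0 | 2.5 | 96.4 |
| 20.0 | 3.9 | 95.3 |
| 30.0 | 4.5 | 90.9 |
| 60.0 | 5.9 | 87.2 |
| 120 | 4.9 | 82.1 |

blue run (percent of the D charged)

| time / h | L / % | D / % |
|---|---|---|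
| 0.333 | 3.4 | 95.5 |
| 0.667 | 3.4 | 92.2 |
| 1.00 | 3.6 | 88.6 |
| 2.00 | 3.8 | 84.8 |
| 4.00 | 2.6 | 74.8 |

(scatter of a reading: 1 percentage point)

- the average divides the monomer in chains by the number of chains begun, living and dead together
- on the list of suspects stand: D + X -> Z + L; D + Z -> L + Z; L + Z -> D + Z; Q + D -> G; Z + D -> J
- the earlier runs do not show the number of chains; that part of a forecast is a guess

- average number of monomer units in a chain (chains begun, living or dead) at 4.0 h
- part of the D that has reacted at 4.0 h

L read 5.9% at 60.0 min and 4.9% at 120 min, so within the scatter it had stopped growing while D went on falling. I took the rest of the lost D as G, formed from Q + D.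

Which concentration set that rate? At 60.0 min, the fraction of D turned to G read 6.90% in green and 7.80% in blue, with 1 percentage point of scatter on each reading. Blue had twice the D at the same Q, yet I could not tell the two apart. So the fractional loss of D did not depend on D, and I read the step as first order in D. Q was the same in both runs, so first order in Q was my assumption.

In green, D and Q were charged equally and, apart from the D that went to L, fell together. The fraction turned to G, divided by the fraction not turned, then grows in step with time. I called the G clock the time at which G equals what remains unturned, which is the inverse of rate constant times charge. The green reading of 13.0% at 120 min gave a clock of 13.4 h.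

At 4.0 h, the clock gave G as 23.0%. Adding L at its last green reading gave me c of 27.9%. If each X began one chain, which was a guess, dp came to 21.3.

The forecast put c lower than I did, at 27%, with dp 21, noting that “The D lost is far more than the L gained”.

The flask gave c of 29.6% and dp of 21.2. With the path from Q + D to G struck out, c was 5.18%.

    D + X → Z + L (k = 35.0 L mol⁻¹ h⁻¹)
    D + Z → L + Z, rate k2*[Z]*[D] (k = 1100 L mol⁻¹ h⁻¹)
    L + Z → D + Z, rate k3*[Z] as long as [L] is above zero (k = 75.0 h⁻¹)
    Q + D → G (k = 0.430 L mol⁻¹ h⁻¹)
    Z + D → J (k = 35.0 L mol⁻¹ h⁻¹)

A neighbour flask was charged with 0.050 M of Q, the rest unchanged. Its D stayed near the charge, with 88% left, so I treated Q as pseudo-first-order on the same clock. That gave 74.2% of its charged Q left at 4.0 h, and the neighbour held 73%.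

(Readings and results were generated by integration for an exercise; scatter was added.)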